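The runs were computed for an exercise; the scatter is artificial.

The ratio we would plot first on a plate is the equivalents of reagent per substrate, [reagent]/[substrate] at charge, because Monday's and Friday's runs moved it and the best target reading moved with it.

| flask | substrate | reagent | base | remark | time |
|---|---|---|---|---|---|
| Monday's | 0.36 M | 0.53 M | 0.0106 M | run made earlier |  |
| Friday's | 0.80 M | 0.53 M | 0.0106 M | run made earlier |  |
| Tuesday's | 0.53 M | 0.53 M | 0.016 M | run made earlier |  |
| flask | 0.53 M | 0.530 M | 0.0106 M |  | 20 min |

- Monday's (time / min: target / %): 0.167: 12.1; 0.333: 26.8; 0.833: 43.5; 2.00: 21.7; 5.00: 2.1; 12.0: 0.3
- Friday's (time / min: target / %): 0.167: 17.8; 0.333: 31.4; 0.833: 24.4; 2.00: 7.8; 5.00: 0.6; 12.0: 0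
- Tuesday's (time / min: target / %): 0.167: 13.4; 0.417: 35.6; 1.33: 28.3; 4.00: 3.9; 12.0: 0

(each reading ± 0.5 percentage points)

- percentages count the substrate that a species holds: one side product counts as two
- the analysis behind the earlier runs scatters by 0.5 percentage points, standard deviation
- steps under discussion: substrate + reagent + by-product -> target + 2 by-product; substrate + reagent -> target + by-product; base + by-product <-> salt; target -> over-reaction product; substrate + target -> side product

* the moment within 20 min at which there is most target
* the amount of target, in percent of the substrate charged, at that time

Monday's run stands at 1.47 equivalents with a best reading of 43.5%, and Friday's at 0.662 with 31.4%. Comparing best readings, and not readings at one clock time, leaves time out, and dividing the logarithm of one change by that of the other gives the peak exponent, the power of the equivalents that the best reading follows between these two runs, 0.408. At 1.00 equivalents the exponent puts our estimate for the flask at 37.1%, and the same interpolation on the times of those readings gives 0.534 min.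

Two doubts follow. Tuesday's run has the flask's substrate and reagent but more base, so can it be ignored? Its extra base is 1.02% of the substrate charged, and its best reading of 35.6% lies below our estimate, so we keep it beside the estimate as a reading from a near recipe, not as a bound. Second, best readings need not be peaks, since a peak can fall between samples, so we commit to slightly above our figure. The exponent has a weakness too: reagent stayed fixed in these runs, so they show substrate changing and never reagent.

The forecast, made separately, says 39% at 0.6 min, adding “With less base, the flask should be slightly earlier and slightly higher”.

The flask gives 40.3% at 0.612 min, which is 3.2 percentage points above what the exponent gave.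

    substrate + reagent + by-product → target + 2 by-product (k = 0.559 L² mol⁻² s⁻¹)
    substrate + reagent → target + by-product (k = 0.0224 L mol⁻¹ s⁻¹)
    base + by-product ⇌ salt, settled at all times (K = 16000 L mol⁻¹)
    target → over-reaction product (k = 0.0135 s⁻¹)
    substrate + target → side product (k = 0.0591 L mol⁻¹ s⁻¹)

Just after the start, target goes to over-reaction product at 0.43 of the rate at which it goes with substrate to side product, a selectivity factor that favours the side product in the flask at that moment. For the neighbour charged with 1.3 M of reagent, 2.45 equiv, the exponent gives 53.6%, and the computed peak is 71.4%.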